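The cyclopent-2-enone is unfolded at its C3–C4 bond into a flat 4H-pyran-4-one: C3 and C4 are the two CH groups flanking the pyranone oxygen, which ends as the C4 hydroxyl. Irradiating (S)-1-(4-oxo-4H-pyran-3-yl)tridecyl acetate joins these carbons by 4π-electrocyclisation to an epoxide-fused oxyallyl zwitterion; the side-chain acetate captures the substituted terminus (C5) anti to the epoxide as a temporary acetoxonium ring, the enolate opens the epoxide, and water hands the acetate back to the side chain. One operation thus exploits the trans-4,5-dioxygenated ring with quaternary C5: it builds the carbocycle, both ring stereocentres and the tertiary carbinol, relayed from one carbinol centre set by CBS reduction.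

Key step: step 6

Remark: CIP analysis of the target gives a (4S,5S) ring (C4 and C5 oxygens trans, C4 hydroxyl cis to the side chain) and a (1S) acetoxy carbinol; the route is drawn for this isomer, and 4H-pyran-4-one and tridecanal are taken as commercial.

Step 1
Reactants: 1 4H-pyran-4-one
Product: 2 3-iodo-4H-pyran-4-one
Conditions: NIS (1.05 equiv), CF3CO2H (0.3 equiv), MeCN, 60 °C, dark
Reagents that add atoms: N-iodosuccinimide, O=C1CCC(=O)N1I
Why: Electrophilic α-iodination of a vinylogous ester: C3 (equivalent to C5) is the β-carbon of the ring enol ether and the nucleophilic site, and one equivalent of reagent should stop at the mono-iodide because the first iodine deactivates the ring; no stereocentre is formed.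

Step 2
Reactants: 2 3-iodo-4H-pyran-4-one, 3 tridecanal
Product: 4 rac-3-(1-hydroxytridecyl)-4H-pyran-4-one
Conditions: CrCl2 (4 equiv), NiCl2 (2 mol %), DMF, 25 °C; aq. work-up
Reagents that add atoms: none
Why: Nozaki–Hiyama–Kishi coupling: zerovalent nickel inserts into the electron-poor alkenyl iodide and transmetalation gives an alkenyl species of trivalent chromium that adds only to the aldehyde, leaves the pyranone carbonyl alone and is too covalent to expel the ring oxygen; the carbinol forms racemic and is corrected in steps 3 and 4.

Step 3
Reactants: 4 rac-3-(1-hydroxytridecyl)-4H-pyran-4-one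
Product: 5 3-tridecanoyl-4H-pyran-4-one
Conditions: Dess–Martin periodinane (1.3 equiv), NaHCO3, CH2Cl2, 0 °C to rt
Reagents that add atoms: none
Why: Dess–Martin oxidation of a secondary alcohol under buffered, non-nucleophilic conditions that should spare the Michael-accepting C2 of the acylpyranone; the racemic centre is erased.

Step 4
Reactants: 5 3-tridecanoyl-4H-pyran-4-one
Product: 6 3-[(1S)-1-hydroxytridecyl]-4H-pyran-4-one
Conditions: (R)-2-methyl-CBS-oxazaborolidine (0.3 equiv), BH3·SMe2 (0.7 equiv), THF, −20 °C; MeOH, then aq. NH4Cl
Reagents that add atoms: none
Why: Corey–Bakshi–Shibata reduction: the exocyclic ketone, the more electrophilic carbonyl, binds the catalyst anti to the sp2 pyranonyl group, which acts as the large aryl-like substituent against the n-alkyl chain, so the (R)-catalyst should deliver hydride to give the S carbinol as it does with aryl n-alkyl ketones.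

Step 5
Reactants: 6 3-[(1S)-1-hydroxytridecyl]-4H-pyran-4-one
Product: 7 (1S)-1-(4-oxo-4H-pyran-3-yl)tridecyl acetate
Conditions: Ac2O (1.5 equiv), Et3N, DMAP (5 mol %), CH2Cl2, 0 °C
Reagents that add atoms: acetic anhydride, CC(=O)OC(C)=O
Why: DMAP-catalysed O-acetylation with retention, since the carbinol C–O bond is not touched; the acetate is both the ester of the target and the internal nucleophile of step 6.

Step 6
Reactants: 7 (1S)-1-(4-oxo-4H-pyran-3-yl)tridecyl acetate
Product: 10 (4S,5S)-5-[(1S)-1-acetoxytridecyl]-4,5-dihydroxycyclopent-2-en-1-one, via epoxide-fused oxyallyl zwitterion 8 (not isolated), via spiro-acetoxonium alkoxide 9 (not isolated)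
Conditions: hν (254 nm, low-pressure Hg lamps, quartz), CF3CH2OH–H2O (98:2), 3 mM, Ar, 20 °C, to about 80% conversion
Reagents that add atoms: water, O
Why: Excitation of the cross-conjugated pyranone is followed by 4π-disrotatory electrocyclisation that bonds the two CH groups flanking the ring oxygen (pyranone C2 and C6, which become C4 and C3 of 10) and so closes the cyclopentene and the oxirane in one event to give the oxyallyl zwitterion 8; the closest known reaction type is the photochemical ring contraction of 4-pyranones to trans-4,5-dioxygenated cyclopent-2-enones, in which the zwitterion is captured by solvent or by a pendant oxygen nucleophile. The neighbouring acetate carbonyl should capture the substituted oxyallyl terminus in a 5-exo-trig closure anti to the oxirane, the enolate then opens the oxirane to the enone and the C4 alkoxide (9), and water adds to the acetoxonium carbon, whose ortho-acid collapses with release of the hindered tertiary oxygen so that the acetate stays on the secondary oxygen. C4 inherits the pyranone oxygen and C5 is attacked from the opposite face, so the two ring oxygens are necessarily trans. The absolute sense is relayed from the side-chain carbinol: in the spiro transition state the dodecyl group should sit over the flat enolate carbon C1 and not beside the sp3 oxirane carbon C4, and because the zwitterion can revert to the pyranone the faster-captured diastereomer is drained, which for the S acetate gives the 4S,5S ring. The step needs capture at C5 and not at the unsubstituted terminus, which the tether secures because the other terminus would demand a seven-membered ring, and it needs that facial preference, the less certain point. High dilution and partial conversion should limit pyranone dimerisation and secondary photolysis of the enone.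

Compound list
1 | 4H-pyran-4-one | O=C1C=COC=C1 | starting material
2 | 3-iodo-4H-pyran-4-one | O=C1C=COC=C1I | intermediate
3 | tridecanal | CCCCCCCCCCCCC=O | starting material
4 | rac-3-(1-hydroxytridecyl)-4H-pyran-4-one | CCCCCCCCCCCCC(O)C1=COC=CC1=O | intermediate
5 | 3-tridecanoyl-4H-pyran-4-one | CCCCCCCCCCCCC(=O)C1=COC=CC1=O | intermediate
6 | 3-[(1S)-1-hydroxytridecyl]-4H-pyran-4-one | CCCCCCCCCCCC[C@H](O)C1=COC=CC1=O | intermediate
7 | (1S)-1-(4-oxo-4H-pyran-3-yl)tridecyl acetate | CCCCCCCCCCCC[C@H](OC(C)=O)C1=COC=CC1=O | intermediate
8 | (1R,5S)-2-[(1S)-1-acetoxytridecyl]-3-oxido-6-oxabicyclo[3.1.0]hex-3-en-2-ylium (oxyallyl zwitterion, cis-fused oxirane) | CCCCCCCCCCCC[C@H](OC(C)=O)[C+]1C([O-])=C[C@@H]2O[C@H]12 | intermediate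
9 | spiro-acetoxonium alkoxide: 2-methyl-1,3-dioxolan-2-ylium spiro-fused at C5 of a 4-oxidocyclopent-2-en-1-one, dodecyl on the dioxolane carbon, ring oxygens at C4 and C5 trans, all three stereocentres arranged as in 10 | CCCCCCCCCCCC[C@@H]1OC(C)=[O+][C@]12C(=O)C=C[C@@H]2[O-] | intermediate
10 | (4S,5S)-5-[(1S)-1-acetoxytridecyl]-4,5-dihydroxycyclopent-2-en-1-one | CCCCCCCCCCCC[C@H](OC(C)=O)[C@]1(O)C(=O)C=C[C@@H]1O | target

Total step count: 6. Longest linear sequence: 6 steps (from 4H-pyran-4-one).

Steps most likely to fail

Step 6. The closure and capture may show poor facial selectivity, because both oxirane faces can form and the tethered acetate may capture both zwitterions at similar rates; photo-transposition to the 2-pyranone may also drain material. The fallback sets out from 6 and comes back at 10, replacing the covalent tether by hydrogen-bond control and plain solvent capture. The free alcohol 6 is irradiated (254 nm, MeCN–H2O 4:1, 3 mM) in the known photohydration mode of 4-pyranones. The side-chain hydroxyl hydrogen-bonds to the pyranone (later oxide) oxygen, which holds its C–O bond in the ring plane and leaves dodecyl on one face and hydrogen on the other. The oxirane should then close on the dodecyl face and water should enter C5 from the hydrogen face. This passes through the zwitterion (1R,5S)-2-[(1S)-1-hydroxytridecyl]-3-oxido-6-oxabicyclo[3.1.0]hex-3-en-2-ylium F1 to the triol (4S,5R)-4,5-dihydroxy-5-[(1S)-1-hydroxytridecyl]cyclopent-2-en-1-one F2, which has the same spatial arrangement as 10 (the C5 descriptor changes only formally). The acetate is then placed with MeC(OMe)3 and PPTS in CH2Cl2, followed by AcOH–H2O. This goes through the cyclic orthoacetate of F2 across O5 and the side-chain oxygen, a 2-methoxy-2-methyl-1,3-dioxolane spiro-fused at C5, F3. That ring is the favoured five-membered one (the trans O4/O5 pair cannot be bridged) and should open to the secondary acetate 10.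

Step 4. Hydride may be delivered to C2 of the push–pull acylpyranone, or the borane and catalyst may be sequestered by the basic ring carbonyl, eroding chemo- and enantioselectivity. The fallback sets out from 2 and 3 and comes back at 6: a catalytic enantioselective Nozaki–Hiyama–Kishi coupling (CrCl2 10 mol %, chiral 2-(oxazolinyl)aryl sulfonamide ligand, NiCl2 2 mol %, Mn, Cp2ZrCl2, MeCN). The C–C bond formation itself then sets the carbinol and steps 3 and 4 fall away; the ligand antipode is the one found to give the S alcohol. It makes no new compound (F0).

Step 2. Iodine may be lost from 2 by protonation of the alkenyl-metal species, or the aldehyde may be consumed by reductive self-coupling before C–C coupling takes place. The fallback sets out from 2 and comes back at 5, bypassing 4 and the oxidation. Zinc insertion (Zn dust, LiCl, THF, 25 °C) should give (4-oxo-4H-pyran-3-yl)zinc iodide F4, a covalent alkenylzinc that tolerates the ring carbonyl. Negishi acylation with tridecanoyl chloride (Pd(PPh3)4 3 mol %, THF) then gives ketone 5 directly.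

Further compounds
F1 | step 6 | (1R,5S)-2-[(1S)-1-hydroxytridecyl]-3-oxido-6-oxabicyclo[3.1.0]hex-3-en-2-ylium | CCCCCCCCCCCC[C@H](O)[C+]1C([O-])=C[C@@H]2O[C@H]12
F2 | step 6 | (4S,5R)-4,5-dihydroxy-5-[(1S)-1-hydroxytridecyl]cyclopent-2-en-1-one | CCCCCCCCCCCC[C@H](O)[C@]1(O)C(=O)C=C[C@@H]1O
F3 | step 6 | cyclic orthoacetate of F2 across O5 and the side-chain oxygen (2-methoxy-2-methyl-1,3-dioxolane spiro-fused at C5, C4 hydroxyl free, mixture at the orthoester carbon) | CCCCCCCCCCCC[C@@H]1OC(C)(OC)O[C@]12C(=O)C=C[C@@H]2O
F0 | step 4 | none | none
F4 | step 2 | (4-oxo-4H-pyran-3-yl)zinc iodide | O=C1C=COC=C1[Zn]I
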